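Target is what you count in this flask, and in the two earlier runs it stands close together at the last reading, although substrate and solid reagent were charged differently.

| setting | epsilon | theta | flask |
|---|---|---|---|
| substrate | 2.1 M | 1.5 M | 1.5 M |
| solid reagent | 1.2 M | 1.8 M | 1.20 M |
| remark | run made earlier | run made earlier |  |
| time |  |  | 25 min |

- epsilon (time / min: target / %): 1.33: 1; 2.00: 1; 3.00: 4; 4.00: 5; 6.00: 6; 10.0: 12; 15.0: 18
- theta (time / min: target / %): 1.33: 0; 2.50: 4; 4.00: 5; 8.00: 6; 15.0: 19

(readings scatter by 2 percentage points)

- target at 25 min, in percent of the substrate charged
- concentration of coupling partner in solution at 6.0 min, in percent of saturation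
- the change that raises the amount of target at 25 min, in percent of the substrate charged most ("none" if none brings more than 2 percentage points) (Saturday's / Thursday's / none)
- amount of target at 25 min, in percent of the substrate charged, after Thursday's

- solid, in amounts per volume of the solution: solid reagent
- at the start none of the solid reagent is in solution
- coupling partner is what solid reagent becomes in solution

- Saturday's: doubling the dissolution coefficient of the solid reagent, all else as stated
- Thursday's: doubling the solubility of the solid reagent, all else as stated

Epsilon gives 18 % and theta 19 % at 15.0 min, with substrate at 2.1 M and 1.5 M, and solid reagent at 1.2 M and 1.8 M. Two settings differ here, so this is an assumption and not a proof: I take the percent yield as independent of the substrate charge, which is pseudo-first-order behaviour, and I let the logarithm of the unreacted fraction fall on a straight line with slope k′. Drawn from zero through epsilon's last reading, this gives k′ = 0.0132 min⁻¹, and so 28.1 % at 25 min.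

The weak link is the start, since no solid reagent is in solution at zero time. So I reforge the line through epsilon's readings at 6.00 min and 15.0 min. The slope, k′ = 0.0152 min⁻¹, the apparent constant I carry forward, is steeper, and the line meets zero at a lag τ = 1.92 min. With a scatter of 2 percentage points on a reading of 6 %, that lag is rough. Running from τ to 25 min in the flask, I commit to 29.5 %. Taking one coupling partner per target, this asks for 0.443 M in the flask, less than the 1.20 M charged.

The forecast says 29.5 %, reached with a slope and a lag of its own, with 98 % of saturation at 6.0 min, and picks Thursday's, giving 49 %. Its ground: “Coupling partner sits near saturation, set by solubility rather than by solid amount or dissolution rate”.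

The flask gives 29.8 %, with coupling partner at 39.3 % of saturation at 6.0 min. Saturday's moves target by 0.37 points and Thursday's by −0.38 points, both less than the 2 points asked for, so the answer is none, and Thursday's gives 29.4 %.

    substrate + coupling partner ⇌ target (K = 3.10 L mol⁻¹, k = 0.00120 L mol⁻¹ s⁻¹)
    2 coupling partner → side product (k = 0.00140 L mol⁻¹ s⁻¹)
    solid reagent ⇌ coupling partner, rate k3*(cs3 - [coupling partner]) while solid is left; crystals form when [coupling partner] > cs3 (solubility = 0.720 M, k = 0.00220 s⁻¹)
    target ⇌ isomer of the product (K = 0.160, k = 0.00210 s⁻¹)

Divide k′ by the forward constant 0.0012 L mol⁻¹ s⁻¹, counting that step alone, and it corresponds to 0.211 M of coupling partner, 29.3 % of the saturation value 0.72 M.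

In the neighbouring flask with 0.30 M of solid reagent, k′ and τ again give 29.5 %, which asks for 0.443 M, more than that charge, and at one coupling partner per target that charge allows at most 20.0 %. That neighbouring flask gives 11.1 % at 25 min.

(The numbers in the tables were generated by integration with made-up constants, noise included.)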